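**Retrosynthetic overview** (sphingoid numbering: C1 = CH2OH, C2 = CHN, C3/C4 = CHOH, C5H2, C6=C7, C8–C11, cyclopropane CH carbons C12/C13, then butyl)
1. The amide N–C(=O) bond is made last from aminotriol 24 and (2R)-2-hydroxypentacosanoic acid 29; the acid comes from methyl (R)-glycidate and a C22 Grignard reagent.
2. C2–N and C3–O are set together by a tethered aminohydroxylation of a (Z)-C2=C3 alkene. A carbamate on O1 closes a temporary oxazolidinone ring (O1–C(=O)–N–C2–C1), and the C4 silyloxy group controls the face.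
3. Key: the homoallylic unit C4(OH)–C5H2–C6=C7 comes from a [2,3]-Wittig rearrangement of the silylpropargyl ether of the (S)-C7 allylic alcohol. The temporary C7–O bond is cleaved, C4–C5 forms, C4 (R) and the (E)-C6=C7 alkene arise by chirality transfer, and the alkyne supplies C2/C3.
4. Tail: the (S)-C7 carbinol comes from enantioselective vinylation of the C7 aldehyde, the C10–C11 bond from Cu-catalysed coupling of a cyclopropylmethyl tosylate, and the trans-cyclopropane from asymmetric Simmons–Smith cyclopropanation of (E)-hept-2-en-1-ol.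
5. Ring order: cyclopropane first (step 1); the temporary oxazolidinone is formed in step 13 and opened in step 14.

Key step: step 7

Remark: the acyl chain of the target SMILES is read as (2R)-2-hydroxypentacosanoyl (C25) and the cyclopropane as trans-(S,S).

**Step 1**
Reactants: 1 (E)-hept-2-en-1-ol
Product: 2 [(1S,2S)-2-butylcyclopropyl]methanol
Conditions: Et2Zn, CH2I2, DME, (4R,5R)-2-butyl-N,N,N',N'-tetramethyl-1,3,2-dioxaborolane-4,5-dicarboxamide (1.2 equiv), CH2Cl2, −10 °C to rt; aq. NH4Cl, then aq. NaOH wash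
Reagents that add atoms: diiodomethane (ICI)
Why: Asymmetric Simmons–Smith cyclopropanation of an allylic alcohol with bis(iodomethyl)zinc and the chiral dioxaborolane ligand; the zinc alkoxide binds the ligand, which directs methylene transfer to one alkene face, the (E)-geometry becomes the trans ring, and the (4R,5R)-ligand should give the (1S,2S) isomer as it does with (E)-cinnamyl alcohol.

**Step 2**
Reactants: 2 [(1S,2S)-2-butylcyclopropyl]methanol
Product: 3 [(1S,2S)-2-butylcyclopropyl]methyl 4-methylbenzenesulfonate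
Conditions: TsCl, Et3N, DMAP (cat.), CH2Cl2, 0 °C; used at once
Reagents that add atoms: 4-methylbenzenesulfonyl chloride (Cc1ccc(cc1)S(=O)(=O)Cl)
Why: Standard sulfonylation of a primary alcohol that touches no stereocentre; the tosylate is kept cold and used directly because cyclopropylcarbinyl sulfonates ionise easily.

**Step 3**
Reactants: 3 [(1S,2S)-2-butylcyclopropyl]methyl 4-methylbenzenesulfonate; 4 5-bromopent-1-ene
Product: 6 (1S,2S)-1-butyl-2-(hex-5-en-1-yl)cyclopropane, via pent-4-enylmagnesium bromide 5 (not isolated)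
Conditions: 4, Mg, THF, rt; then 3, Li2CuCl4 (3 mol%), THF, −78 °C to 0 °C
Reagents that add atoms: none
Why: Copper-catalysed alkyl–alkyl cross-coupling of a primary tosylate with a Grignard reagent; displacement by the organocuprate is SN2-like and avoids a free cyclopropylcarbinyl radical or cation, so the ring and both stereocentres should survive.

**Step 4**
Reactants: 6 (1S,2S)-1-butyl-2-(hex-5-en-1-yl)cyclopropane
Product: 8 5-[(1S,2S)-2-butylcyclopropyl]pentanal, via ozonide 7 (not isolated)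
Conditions: O3, CH2Cl2, −78 °C; then PPh3, −78 °C to rt
Reagents that add atoms: ozone ([O-][O+]=O)
Why: Ozonolysis with reductive work-up cleaves the only alkene to the C7 aldehyde; the saturated cyclopropane is inert to ozone at −78 °C.

**Step 5**
Reactants: 8 5-[(1S,2S)-2-butylcyclopropyl]pentanal
Product: 9 (3S)-7-[(1S,2S)-2-butylcyclopropyl]hept-1-en-3-ol
Conditions: divinylzinc (salt-free, 1.5 equiv), (+)-3-exo-(dimethylamino)isoborneol [(+)-DAIB] (5 mol%), toluene/Et2O, 0 °C; aq. NH4Cl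
Reagents that add atoms: divinylzinc (C=C[Zn]C=C)
Why: Amino-alcohol-catalysed enantioselective addition of an alkenylzinc reagent to an aldehyde; the (+)-DAIB zinc chelate should deliver vinyl to the Re face of 8 (the (−)-ligand is known to direct zinc reagents to the Si face), which sets C7 as (S).

**Step 6**
Reactants: 9 (3S)-7-[(1S,2S)-2-butylcyclopropyl]hept-1-en-3-ol; 10 (3-bromoprop-1-yn-1-yl)trimethylsilane
Product: 11 (3-{[(3S)-7-[(1S,2S)-2-butylcyclopropyl]hept-1-en-3-yl]oxy}prop-1-yn-1-yl)trimethylsilane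
Conditions: NaH, THF, 0 °C; then 10, Bu4NI (cat.), 0 °C to rt
Reagents that add atoms: none
Why: Williamson ether synthesis on the sodium alkoxide; no bond to C7 is broken, so its configuration is kept.

**Step 7**
Reactants: 11 (3-{[(3S)-7-[(1S,2S)-2-butylcyclopropyl]hept-1-en-3-yl]oxy}prop-1-yn-1-yl)trimethylsilane
Product: 14 (3R,5E)-10-[(1S,2S)-2-butylcyclopropyl]dec-5-en-1-yn-3-ol, via α-lithio ether 12 (not isolated), via lithium alkoxide 13 (not isolated)
Conditions: n-BuLi (1.5 equiv), THF, −78 °C, 4 h; then MeOH, K2CO3, −78 °C to rt; aq. NH4Cl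
Reagents that add atoms: none
Why: Deprotonation at the propargylic O–CH2 gives an α-oxy propargyl carbanion that should undergo a concerted suprafacial [2,3]-Wittig rearrangement through a five-membered envelope transition state, forming C4–C5 while the temporary C7–O bond breaks; the closest precedent is the rearrangement of (trimethylsilyl)propargyl ethers of enantioenriched secondary allylic alcohols. No ring is closed: the C7 stereocentre is traded for the C4 carbinol centre and the C6=C7 double bond. The C8 chain on C7 sits pseudo-equatorial in the envelope, which gives the (E)-alkene, and the silylalkynyl group on the carbanion carbon sits exo, away from the C6–H, so the (S)-configured C7–O bond should deliver the new bond to the face that makes C4 (R). The step needs [2,3] over [1,2] shift (secured by −78 °C and the propargyl-stabilised anion), deprotonation at the propargylic CH2 and not at the allylic C7–H (secured by the higher acidity of the former), and E/exo over Z/endo geometry (secured by the bulky Me3Si-alkynyl group and the unbranched C8 chain). Methanolic K2CO3 in the same flask then removes the C-silyl group and leaves the terminal alkyne that supplies C3 and C2.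

**Step 8**
Reactants: 14 (3R,5E)-10-[(1S,2S)-2-butylcyclopropyl]dec-5-en-1-yn-3-ol
Product: 15 tert-butyl{[(3R,5E)-10-[(1S,2S)-2-butylcyclopropyl]dec-5-en-1-yn-3-yl]oxy}dimethylsilane
Conditions: TBSCl, imidazole, DMF, rt
Reagents that add atoms: tert-butyl(chloro)dimethylsilane (CC(C)(C)[Si](C)(C)Cl)
Why: Imidazole-promoted silylation of the secondary propargylic alcohol; the bulky silyl ether protects O4 and later shields one face of the C2=C3 alkene.

**Step 9**
Reactants: 15 tert-butyl{[(3R,5E)-10-[(1S,2S)-2-butylcyclopropyl]dec-5-en-1-yn-3-yl]oxy}dimethylsilane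
Product: 17 (4R,6E)-11-[(1S,2S)-2-butylcyclopropyl]-4-{[tert-butyl(dimethyl)silyl]oxy}undec-6-en-2-yn-1-ol, via lithium acetylide 16 (not isolated)
Conditions: n-BuLi, THF, −78 °C; then (CH2O)n, −78 °C to rt; aq. NH4Cl
Reagents that add atoms: formaldehyde, as paraformaldehyde (C=O)
Why: Acetylide hydroxymethylation: the lithium acetylide adds to formaldehyde and brings in C1; no stereocentre is affected.

**Step 10**
Reactants: 17 (4R,6E)-11-[(1S,2S)-2-butylcyclopropyl]-4-{[tert-butyl(dimethyl)silyl]oxy}undec-6-en-2-yn-1-ol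
Product: 18 (2Z,4R,6E)-11-[(1S,2S)-2-butylcyclopropyl]-4-{[tert-butyl(dimethyl)silyl]oxy}undeca-2,6-dien-1-ol
Conditions: H2 (1 atm), Lindlar catalyst, quinoline, EtOAc, rt
Reagents that add atoms: none
Why: Lindlar semi-hydrogenation is a syn addition that should stop at the (Z)-C2=C3 alkene; the (E)-disubstituted C6=C7 alkene and the cyclopropane are not reduced over the poisoned catalyst.

**Step 11**
Reactants: 18 (2Z,4R,6E)-11-[(1S,2S)-2-butylcyclopropyl]-4-{[tert-butyl(dimethyl)silyl]oxy}undeca-2,6-dien-1-ol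
Product: 20 (2Z,4R,6E)-11-[(1S,2S)-2-butylcyclopropyl]-4-{[tert-butyl(dimethyl)silyl]oxy}undeca-2,6-dien-1-yl N-hydroxycarbamate, via imidazole carboxylate 19 (not isolated)
Conditions: CDI, MeCN, rt; then NH2OH·HCl, imidazole, 0 °C to rt
Reagents that add atoms: 1,1'-carbonyldiimidazole (O=C(n1ccnc1)n1ccnc1); hydroxylamine hydrochloride (NO.Cl)
Why: Acyl transfer: the primary allylic alcohol is converted to its imidazole carboxylate, which hydroxylamine attacks at nitrogen to give the N-hydroxycarbamate.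

**Step 12**
Reactants: 20 (2Z,4R,6E)-11-[(1S,2S)-2-butylcyclopropyl]-4-{[tert-butyl(dimethyl)silyl]oxy}undeca-2,6-dien-1-yl N-hydroxycarbamate
Product: 21 (2Z,4R,6E)-11-[(1S,2S)-2-butylcyclopropyl]-4-{[tert-butyl(dimethyl)silyl]oxy}undeca-2,6-dien-1-yl N-[(pentafluorobenzoyl)oxy]carbamate
Conditions: C6F5COCl, Et3N, CH2Cl2, −20 °C
Reagents that add atoms: pentafluorobenzoyl chloride (O=C(Cl)c1c(F)c(F)c(F)c(F)c1F)
Why: Selective O-acylation of the acidic N–OH group gives the N-aroyloxy carbamate, which is both the nitrogen source and the internal oxidant for the next step.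

**Step 13**
Reactants: 21 (2Z,4R,6E)-11-[(1S,2S)-2-butylcyclopropyl]-4-{[tert-butyl(dimethyl)silyl]oxy}undeca-2,6-dien-1-yl N-[(pentafluorobenzoyl)oxy]carbamate
Product: 22 (4S)-4-[(1S,2R,4E)-9-[(1S,2S)-2-butylcyclopropyl]-2-{[tert-butyl(dimethyl)silyl]oxy}-1-hydroxynon-4-en-1-yl]-1,3-oxazolidin-2-one
Conditions: K2OsO2(OH)4 (1–2 mol%), t-BuOH/H2O 3:1 (MeCN as cosolvent if needed), rt
Reagents that add atoms: water (O)
Why: Tethered aminohydroxylation: Os(VI) is oxidised by the N–O bond to an Os(VIII) imido species held on O1, which adds syn across the (Z)-C2=C3 alkene with N at C2 (five-membered oxazolidinone) and O at C3, so C2/C3 come out erythro, and attack anti to the C4 silyloxy group in the A(1,3)-minimised conformer (the empirical rule for osmylation of (Z)-allylic ethers) should give (2S,3S); the C6=C7 alkene should be spared because the oxidant is delivered intramolecularly and each molecule carries one oxidising equivalent.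

**Step 14**
Reactants: 22 (4S)-4-[(1S,2R,4E)-9-[(1S,2S)-2-butylcyclopropyl]-2-{[tert-butyl(dimethyl)silyl]oxy}-1-hydroxynon-4-en-1-yl]-1,3-oxazolidin-2-one
Product: 24 (2S,3S,4R,6E)-2-amino-11-[(1S,2S)-2-butylcyclopropyl]undec-6-ene-1,3,4-triol, via oxazolidinone diol 23 (not isolated)
Conditions: HCl (1 M in MeOH), rt; then NaOH (6 M aq., excess), EtOH, 85 °C
Reagents that add atoms: none
Why: Acid-catalysed methanolysis removes the silyl ether and hydroxide then hydrolyses the cyclic carbamate (the temporary tether) to the free 2-amino-1,3,4-triol; no bond to a stereocentre is broken.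

**Step 15**
Reactants: 25 1-bromodocosane; 26 methyl (2R)-oxirane-2-carboxylate
Product: 29 (2R)-2-hydroxypentacosanoic acid, via docosylmagnesium bromide 27 (not isolated), via methyl ester 28 (not isolated)
Conditions: 25, Mg, THF, 40 °C; then 26, CuI (10 mol%), THF, −30 °C; then LiOH, H2O/MeOH, rt; aq. HCl
Reagents that add atoms: lithium hydroxide ([Li+].[OH-])
Why: Copper-catalysed Grignard opening of the glycidate at the unsubstituted C3 (SN2 at CH2) leaves the C2 stereocentre untouched, so the (R)-epoxide should give the (R)-2-hydroxy ester, which is saponified in the same flask.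

**Step 16**
Reactants: 24 (2S,3S,4R,6E)-2-amino-11-[(1S,2S)-2-butylcyclopropyl]undec-6-ene-1,3,4-triol; 29 (2R)-2-hydroxypentacosanoic acid
Product: 31 (2R)-N-[(2S,3S,4R,6E)-11-[(1S,2S)-2-butylcyclopropyl]-1,3,4-trihydroxyundec-6-en-2-yl]-2-hydroxypentacosanamide (target), via benzotriazolyl ester 30 (not isolated)
Conditions: EDC·HCl, HOBt, THF/DMF, rt to 40 °C
Reagents that add atoms: none
Why: Carbodiimide/HOBt amide coupling; the primary amine of 24 is far more nucleophilic than its hydroxyl groups, and the active ester forms under conditions that should not epimerise the α-hydroxy acid.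

**Compound list**
1 | (E)-hept-2-en-1-ol | CCCC/C=C/CO | starting material
2 | [(1S,2S)-2-butylcyclopropyl]methanol | OC[C@H]1C[C@@H]1CCCC | intermediate
3 | [(1S,2S)-2-butylcyclopropyl]methyl 4-methylbenzenesulfonate | Cc1ccc(cc1)S(=O)(=O)OC[C@H]1C[C@@H]1CCCC | intermediate
4 | 5-bromopent-1-ene | C=CCCCBr | starting material
5 | pent-4-en-1-ylmagnesium bromide | C=CCCC[Mg]Br | intermediate (not isolated)
6 | (1S,2S)-1-butyl-2-(hex-5-en-1-yl)cyclopropane | C=CCCCC[C@H]1C[C@@H]1CCCC | intermediate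
7 | 3-{4-[(1S,2S)-2-butylcyclopropyl]butyl}-1,2,4-trioxolane (ozonide) | C1OOC(O1)CCCC[C@H]2C[C@@H]2CCCC | intermediate (not isolated)
8 | 5-[(1S,2S)-2-butylcyclopropyl]pentanal | O=CCCCC[C@H]1C[C@@H]1CCCC | intermediate
9 | (3S)-7-[(1S,2S)-2-butylcyclopropyl]hept-1-en-3-ol | C=C[C@@H](O)CCCC[C@H]1C[C@@H]1CCCC | intermediate
10 | (3-bromoprop-1-yn-1-yl)trimethylsilane | C[Si](C)(C)C#CCBr | starting material
11 | (3-{[(3S)-7-[(1S,2S)-2-butylcyclopropyl]hept-1-en-3-yl]oxy}prop-1-yn-1-yl)trimethylsilane | C=C[C@@H](OCC#C[Si](C)(C)C)CCCC[C@H]1C[C@@H]1CCCC | intermediate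
12 | α-lithio ether: 11 lithiated at the O–CH2 carbon | C=C[C@@H](OC([Li])C#C[Si](C)(C)C)CCCC[C@H]1C[C@@H]1CCCC | intermediate (not isolated)
13 | lithium (3R,5E)-10-[(1S,2S)-2-butylcyclopropyl]-1-(trimethylsilyl)dec-5-en-1-yn-3-olate | C[Si](C)(C)C#C[C@H]([O-])C/C=C/CCCC[C@H]1C[C@@H]1CCCC.[Li+] | intermediate (not isolated)
14 | (3R,5E)-10-[(1S,2S)-2-butylcyclopropyl]dec-5-en-1-yn-3-ol | C#C[C@H](O)C/C=C/CCCC[C@H]1C[C@@H]1CCCC | intermediate
15 | tert-butyl{[(3R,5E)-10-[(1S,2S)-2-butylcyclopropyl]dec-5-en-1-yn-3-yl]oxy}dimethylsilane | C#C[C@H](O[Si](C)(C)C(C)(C)C)C/C=C/CCCC[C@H]1C[C@@H]1CCCC | intermediate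
16 | lithium acetylide of 15 | [Li]C#C[C@H](O[Si](C)(C)C(C)(C)C)C/C=C/CCCC[C@H]1C[C@@H]1CCCC | intermediate (not isolated)
17 | (4R,6E)-11-[(1S,2S)-2-butylcyclopropyl]-4-{[tert-butyl(dimethyl)silyl]oxy}undec-6-en-2-yn-1-ol | OCC#C[C@H](O[Si](C)(C)C(C)(C)C)C/C=C/CCCC[C@H]1C[C@@H]1CCCC | intermediate
18 | (2Z,4R,6E)-11-[(1S,2S)-2-butylcyclopropyl]-4-{[tert-butyl(dimethyl)silyl]oxy}undeca-2,6-dien-1-ol | OC/C=C\[C@H](O[Si](C)(C)C(C)(C)C)C/C=C/CCCC[C@H]1C[C@@H]1CCCC | intermediate
19 | (2Z,4R,6E)-11-[(1S,2S)-2-butylcyclopropyl]-4-{[tert-butyl(dimethyl)silyl]oxy}undeca-2,6-dien-1-yl 1H-imidazole-1-carboxylate | O=C(OC/C=C\[C@H](O[Si](C)(C)C(C)(C)C)C/C=C/CCCC[C@H]1C[C@@H]1CCCC)n1ccnc1 | intermediate (not isolated)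
20 | (2Z,4R,6E)-11-[(1S,2S)-2-butylcyclopropyl]-4-{[tert-butyl(dimethyl)silyl]oxy}undeca-2,6-dien-1-yl N-hydroxycarbamate | ONC(=O)OC/C=C\[C@H](O[Si](C)(C)C(C)(C)C)C/C=C/CCCC[C@H]1C[C@@H]1CCCC | intermediate
21 | (2Z,4R,6E)-11-[(1S,2S)-2-butylcyclopropyl]-4-{[tert-butyl(dimethyl)silyl]oxy}undeca-2,6-dien-1-yl N-[(pentafluorobenzoyl)oxy]carbamate | O=C(ONC(=O)OC/C=C\[C@H](O[Si](C)(C)C(C)(C)C)C/C=C/CCCC[C@H]1C[C@@H]1CCCC)c1c(F)c(F)c(F)c(F)c1F | intermediate
22 | (4S)-4-[(1S,2R,4E)-9-[(1S,2S)-2-butylcyclopropyl]-2-{[tert-butyl(dimethyl)silyl]oxy}-1-hydroxynon-4-en-1-yl]-1,3-oxazolidin-2-one | O=C1N[C@@H](CO1)[C@H](O)[C@H](O[Si](C)(C)C(C)(C)C)C/C=C/CCCC[C@H]2C[C@@H]2CCCC | intermediate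
23 | (4S)-4-[(1S,2R,4E)-9-[(1S,2S)-2-butylcyclopropyl]-1,2-dihydroxynon-4-en-1-yl]-1,3-oxazolidin-2-one | O=C1N[C@@H](CO1)[C@H](O)[C@H](O)C/C=C/CCCC[C@H]2C[C@@H]2CCCC | intermediate (not isolated)
24 | (2S,3S,4R,6E)-2-amino-11-[(1S,2S)-2-butylcyclopropyl]undec-6-ene-1,3,4-triol | N[C@@H](CO)[C@H](O)[C@H](O)C/C=C/CCCC[C@H]1C[C@@H]1CCCC | intermediate
25 | 1-bromodocosane | CCCCCCCCCCCCCCCCCCCCCCBr | starting material
26 | methyl (2R)-oxirane-2-carboxylate | COC(=O)[C@H]1CO1 | starting material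
27 | docosylmagnesium bromide | CCCCCCCCCCCCCCCCCCCCCC[Mg]Br | intermediate (not isolated)
28 | methyl (2R)-2-hydroxypentacosanoate | CCCCCCCCCCCCCCCCCCCCCCC[C@@H](O)C(=O)OC | intermediate (not isolated)
29 | (2R)-2-hydroxypentacosanoic acid | CCCCCCCCCCCCCCCCCCCCCCC[C@@H](O)C(=O)O | intermediate
30 | 1H-benzotriazol-1-yl (2R)-2-hydroxypentacosanoate | CCCCCCCCCCCCCCCCCCCCCCC[C@@H](O)C(=O)On1nnc2ccccc12 | intermediate (not isolated)
31 | (2R)-N-[(2S,3S,4R,6E)-11-[(1S,2S)-2-butylcyclopropyl]-1,3,4-trihydroxyundec-6-en-2-yl]-2-hydroxypentacosanamide | CCCCCCCCCCCCCCCCCCCCCCC[C@@H](O)C(=O)N[C@@H](CO)[C@H](O)[C@H](O)C/C=C/CCCC[C@H]1C[C@@H]1CCCC | target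

**Step count**
Total step count: 16. Longest linear sequence: 15 steps (steps 1–14 and 16); step 15 is a one-step side branch.

**Steps most likely to fail**

1. Step 13 (tethered aminohydroxylation). The osmium–nitrogen delivery may occur with poor facial selectivity (attack syn to the silyloxy group), the C6=C7 alkene may be oxidised by free Os(VIII), or the N–O ester may hydrolyse before nitrogen transfer. The fallback sets out from 17 and comes back to the route at 24. Red-Al reduction of 17 in THF should give the (2E)-allylic alcohol (2E,4R,6E)-11-[(1S,2S)-2-butylcyclopropyl]-4-{[tert-butyl(dimethyl)silyl]oxy}undeca-2,6-dien-1-ol F1. Sharpless asymmetric epoxidation with D-(−)-diethyl tartrate, Ti(OiPr)4 and t-BuOOH, under reagent control, should give the (2R,3S)-epoxy alcohol F2. Cl3CCN with catalytic DBU should give the trichloroacetimidate F3. Et2AlCl in CH2Cl2 should open the epoxide at C2 in a 5-exo mode with inversion to give the 2-(trichloromethyl)oxazoline F4, which carries N at C2 (S) and the free C3 hydroxyl (S). Aqueous HCl in THF/MeOH, followed by basification, should hydrolyse the oxazoline, remove the silyl ether, and give 24.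

2. Step 7 ([2,3]-Wittig rearrangement). Chirality transfer may be incomplete if the endo transition state competes, the E/Z ratio may erode, or a [1,2]-shift may intervene. The fallback sets out from 9 and comes back to the route at 14, using a [3,3] instead of a [2,3] shift. Mitsunobu esterification of 9 with [(4-methoxybenzyl)oxy]acetic acid (PPh3, DIAD) inverts C7 and should give (3R)-7-[(1S,2S)-2-butylcyclopropyl]hept-1-en-3-yl [(4-methoxybenzyl)oxy]acetate F5. Ireland–Claisen rearrangement (LiHMDS, Me3SiCl/Et3N, THF, −78 °C to rt) of the chelated (Z)-enolate, through a chair with the C8 chain equatorial, should give the (2R,4E)-acid F6. LiAlH4 reduction should give the alcohol F7, Dess–Martin oxidation the aldehyde F8, and Ohira–Bestmann homologation the alkyne PMB ether F9. DDQ in wet CH2Cl2 removes the PMB group and returns 14.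

3. Step 5 (enantioselective vinylation). Vinyl transfer to an unbranched aldehyde may be insufficiently enantioselective because of uncatalysed background addition or residual magnesium salts. The fallback sets out from 8 and comes back to the route at 9. Vinylmagnesium bromide (THF, −78 °C) should give the C3-epimeric alcohol (3RS)-7-[(1S,2S)-2-butylcyclopropyl]hept-1-en-3-ol F10. Sharpless kinetic resolution (Ti(OiPr)4, D-(−)-diisopropyl tartrate, t-BuOOH 0.6 equiv, 4 Å molecular sieves, CH2Cl2, −20 °C) should epoxidise the (3R)-epimer and leave (3S)-9, which is separated by chromatography.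

**Further compounds**
F1 | step 13 | (2E,4R,6E)-11-[(1S,2S)-2-butylcyclopropyl]-4-{[tert-butyl(dimethyl)silyl]oxy}undeca-2,6-dien-1-ol | OC/C=C/[C@H](O[Si](C)(C)C(C)(C)C)C/C=C/CCCC[C@H]1C[C@@H]1CCCC
F2 | step 13 | {(2R,3S)-3-[(1R,3E)-8-[(1S,2S)-2-butylcyclopropyl]-1-{[tert-butyl(dimethyl)silyl]oxy}oct-3-en-1-yl]oxiran-2-yl}methanol | OC[C@H]1O[C@@H]1[C@H](O[Si](C)(C)C(C)(C)C)C/C=C/CCCC[C@H]2C[C@@H]2CCCC
F3 | step 13 | {(2R,3S)-3-[(1R,3E)-8-[(1S,2S)-2-butylcyclopropyl]-1-{[tert-butyl(dimethyl)silyl]oxy}oct-3-en-1-yl]oxiran-2-yl}methyl 2,2,2-trichloroacetimidate | ClC(Cl)(Cl)C(=N)OC[C@H]1O[C@@H]1[C@H](O[Si](C)(C)C(C)(C)C)C/C=C/CCCC[C@H]2C[C@@H]2CCCC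
F4 | step 13 | (1S,2R,4E)-9-[(1S,2S)-2-butylcyclopropyl]-2-{[tert-butyl(dimethyl)silyl]oxy}-1-[(4S)-2-(trichloromethyl)-4,5-dihydro-1,3-oxazol-4-yl]non-4-en-1-ol | ClC(Cl)(Cl)C1=N[C@@H](CO1)[C@H](O)[C@H](O[Si](C)(C)C(C)(C)C)C/C=C/CCCC[C@H]2C[C@@H]2CCCC
F5 | step 7 | (3R)-7-[(1S,2S)-2-butylcyclopropyl]hept-1-en-3-yl [(4-methoxybenzyl)oxy]acetate | C=C[C@H](OC(=O)COCc1ccc(OC)cc1)CCCC[C@H]2C[C@@H]2CCCC
F6 | step 7 | (2R,4E)-9-[(1S,2S)-2-butylcyclopropyl]-2-[(4-methoxybenzyl)oxy]non-4-enoic acid | OC(=O)[C@H](OCc1ccc(OC)cc1)C/C=C/CCCC[C@H]2C[C@@H]2CCCC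
F7 | step 7 | (2R,4E)-9-[(1S,2S)-2-butylcyclopropyl]-2-[(4-methoxybenzyl)oxy]non-4-en-1-ol | OC[C@H](OCc1ccc(OC)cc1)C/C=C/CCCC[C@H]2C[C@@H]2CCCC
F8 | step 7 | (2R,4E)-9-[(1S,2S)-2-butylcyclopropyl]-2-[(4-methoxybenzyl)oxy]non-4-enal | O=C[C@H](OCc1ccc(OC)cc1)C/C=C/CCCC[C@H]2C[C@@H]2CCCC
F9 | step 7 | 1-({[(3R,5E)-10-[(1S,2S)-2-butylcyclopropyl]dec-5-en-1-yn-3-yl]oxy}methyl)-4-methoxybenzene | C#C[C@H](OCc1ccc(OC)cc1)C/C=C/CCCC[C@H]2C[C@@H]2CCCC
F10 | step 5 | (3RS)-7-[(1S,2S)-2-butylcyclopropyl]hept-1-en-3-ol | C=CC(O)CCCC[C@H]1C[C@@H]1CCCC
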